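## Retrosynthetic overview

1. Bromophycolide E ⇐ MOM removal ⇐ C10/C11 bromohydrin by bromide opening of the (10S,11S)-epoxide of a macrocyclic E-alkene.
2. The 15-membered macrolactone (second ring formed) ⇐ Yamaguchi lactonisation at O–C14 of a seco acid.
3. C9–C10 bond ⇐ Negishi sp3–sp2 coupling of a bromocyclohexane ethyl iodide (arene + C1–C9) with an E-vinyl iodide (C10–C16, C14 set by CBS reduction).
4. Bromocyclohexane (first ring formed; C2 and C7 set, C6 carried in) ⇐ proposed enantiospecific bromonium/allylsilane cyclisation of an acyclic (6S,7R)-bromohydrin trifluoroacetate ⇐ (6R,7R)-epoxide (Shi).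
5. Acyclic precursor ⇐ but-3-yn-1-ol, methyl acetoacetate, Me3SiCH2MgCl and methyl 4-hydroxy-3-iodobenzoate.

Assumption: locants C1–C16 follow the diterpene chain (C1 benzylic CH2; C2–C7 the cyclohexane, C3 carrying the exocyclic methylene, C6 = CHBr, C7 quaternary; C10/C11 bromohydrin; C14 ester carbinol; C15/C16 isopropenyl), TBDPS = tert-butyldiphenylsilyl, TBS = tert-butyldimethylsilyl, MOM = methoxymethyl, and both enantiomers of the Shi ketone are taken as available.

## Route

Step 1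
Reactants: 1 but-3-yn-1-ol
Product: 2 (but-3-yn-1-yloxy)(tert-butyl)diphenylsilane
Conditions: TBDPSCl, imidazole, DMF, 0 °C→rt
Reagents that add atoms: tert-butyl(chloro)diphenylsilane, CC(C)(C)[Si](Cl)(c1ccccc1)c1ccccc1
Why: Silyl ether formation on the primary alcohol; the bulky, non-nucleophilic TBDPS ether later keeps the C9 oxygen from trapping the bromonium ion.

Step 2
Reactants: 2 (but-3-yn-1-yloxy)(tert-butyl)diphenylsilane
Product: 5 (2E)-5-(TBDPS-oxy)-3-methylpent-2-en-1-ol, via vinylalane 3 (not isolated), via lithium alanate 4 (not isolated)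
Conditions: AlMe3, Cp2ZrCl2 (25 mol %), CH2Cl2, 0 °C→rt; n-BuLi, THF, −78 °C; (CH2O)n, −78 °C→rt
Reagents that add atoms: trimethylaluminium, C[Al](C)C; formaldehyde (as paraformaldehyde), C=O
Why: Negishi zirconium-catalysed carboalumination adds Me and Al syn across the alkyne with Me on the internal carbon, and hydroxymethylation of the alanate with retention gives the E allylic alcohol (C5–C9).

Step 3
Reactants: 5 (2E)-5-(TBDPS-oxy)-3-methylpent-2-en-1-ol
Product: 6 (2E)-1-bromo-5-(TBDPS-oxy)-3-methylpent-2-ene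
Conditions: CBr4, PPh3, CH2Cl2, 0 °C
Reagents that add atoms: tetrabromomethane, BrC(Br)(Br)Br
Why: Appel bromination is an SN2 displacement at the primary allylic carbon and leaves the alkene geometry untouched.

Step 4
Reactants: 6 (2E)-1-bromo-5-(TBDPS-oxy)-3-methylpent-2-ene; 7 methyl acetoacetate
Product: 9 methyl (6E)-9-(TBDPS-oxy)-7-methyl-3-oxonon-6-enoate, via acetoacetate dianion 8 (not isolated)
Conditions: 7, NaH, THF, 0 °C; n-BuLi, 0 °C; then 6, 0 °C→rt; aq. HCl quench
Reagents that add atoms: none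
Why: Weiler dianion alkylation, in which the more reactive terminal carbanion of the acetoacetate dianion displaces the allylic bromide (SN2) and forms C4–C5.

Step 5
Reactants: 9 methyl (6E)-9-(TBDPS-oxy)-7-methyl-3-oxonon-6-enoate
Product: 10 methyl (2Z,6E)-9-(TBDPS-oxy)-7-methyl-3-(triflyloxy)nona-2,6-dienoate
Conditions: NaH, Et2O, 0 °C; then Tf2O, 0 °C
Reagents that add atoms: trifluoromethanesulfonic anhydride, O=S(=O)(OS(=O)(=O)C(F)(F)F)C(F)(F)F
Why: O-sulfonylation of the chelated sodium enolate gives the Z enol triflate (OTf cis to CO2Me), which fixes the C2=C3 geometry.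

Step 6
Reactants: 10 methyl (2Z,6E)-9-(TBDPS-oxy)-7-methyl-3-(triflyloxy)nona-2,6-dienoate
Product: 11 methyl (2Z,6E)-9-(TBDPS-oxy)-7-methyl-3-[(trimethylsilyl)methyl]nona-2,6-dienoate
Conditions: Me3SiCH2MgCl, Pd(PPh3)4 (5 mol %), THF, 0 °C→rt
Reagents that add atoms: [(trimethylsilyl)methyl]magnesium chloride, C[Si](C)(C)C[Mg]Cl
Why: Kumada–Corriu cross-coupling of the enol triflate proceeds with retention, placing CH2SiMe3 cis to the ester and C4 trans to C1 as the chair cyclisation later requires.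

Step 7
Reactants: 11 methyl (2Z,6E)-9-(TBDPS-oxy)-7-methyl-3-[(trimethylsilyl)methyl]nona-2,6-dienoate
Product: 12 (6R,7R)-epoxy enoate
Conditions: D-fructose-derived Shi ketone (30 mol %), KHSO5 (as 2KHSO5·KHSO4·K2SO4), K2CO3, Bu4NHSO4, MeCN/CH2(OMe)2/H2O, pH 10.5, 0 °C
Reagents that add atoms: potassium peroxymonosulfate KHSO5, [K+].[O-]S(=O)(=O)OO
Why: Shi asymmetric epoxidation, in which the chiral dioxirane attacks only the electron-rich C6=C7 alkene (the ester-conjugated C2=C3 is inert) through the spiro transition state and sets 6R,7R.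

Step 8
Reactants: 12 (6R,7R)-epoxy enoate
Product: 13 (2Z;6R,7R)-epoxy allylic alcohol
Conditions: i-Bu2AlH, CH2Cl2, −78 °C; aq. KNaC4H4O6 work-up
Reagents that add atoms: none
Why: 1,2-Reduction of the enoate by i-Bu2AlH at −78 °C gives the allylic alcohol without touching the trisubstituted epoxide or the C–Si bond.

Step 9
Reactants: 13 (2Z;6R,7R)-epoxy allylic alcohol
Product: 15 (2Z;6R,7R)-epoxy allylic chloride, via mesylate 14 (not isolated)
Conditions: MsCl, 2,4,6-collidine, LiCl, DMF, 0 °C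
Reagents that add atoms: lithium chloride, [Li+].[Cl-]
Why: Collington–Meyers chlorination (SN2 displacement of the in-situ mesylate by chloride) under buffered, non-ionising conditions avoids the allyl cation that would eliminate the silyl group.

Step 10
Reactants: 16 methyl 4-hydroxy-3-iodobenzoate
Product: 17 methyl 3-iodo-4-(methoxymethoxy)benzoate
Conditions: MOMCl, i-Pr2NEt, CH2Cl2, 0 °C→rt
Reagents that add atoms: chloromethyl methyl ether, COCCl
Why: Phenol O-alkylation to the MOM ether, which survives organometallic, basic and fluoride steps and is removed last under mild Lewis-acid conditions.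

Step 11
Reactants: 17 methyl 3-iodo-4-(methoxymethoxy)benzoate; 15 (2Z;6R,7R)-epoxy allylic chloride
Product: 19 (2Z;6R,7R)-aryl epoxide, via arylmagnesium chloride 18 (not isolated)
Conditions: 17, i-PrMgCl·LiCl, THF, −40 °C; then Li2CuCl4 (5 mol %), 15, −40→0 °C
Reagents that add atoms: none
Why: Iodine–magnesium exchange (ester tolerated at −40 °C) followed by copper-catalysed SN2 allylic arylation, which goes to the α-carbon because the γ-carbon is fully substituted and keeps the alkene geometry.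

Step 12
Reactants: 19 (2Z;6R,7R)-aryl epoxide
Product: 20 (2Z;6S,7R)-6-bromo-7-hydroxy bromohydrin
Conditions: Li2NiBr4, THF, 0 °C→rt
Reagents that add atoms: dilithium tetrabromonickelate Li2NiBr4, [Li+].[Li+].Br[Ni-2](Br)(Br)Br
Why: SN2 opening of the trisubstituted epoxide by soft bromide at the less substituted C6 with inversion gives the 6S bromide anti to the untouched 7R tertiary alcohol.

Step 13
Reactants: 20 (2Z;6S,7R)-6-bromo-7-hydroxy bromohydrin
Product: 21 (2Z;6S,7R)-6-bromo-7-trifluoroacetate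
Conditions: (CF3CO)2O, pyridine, CH2Cl2, −20 °C
Reagents that add atoms: trifluoroacetic anhydride, O=C(OC(=O)C(F)(F)F)C(F)(F)F
Why: O-Acylation of the tertiary alcohol installs a neutral nucleofuge without touching any stereocentre.

Step 14
Reactants: 21 (2Z;6S,7R)-6-bromo-7-trifluoroacetate
Product: 23 (2R,6S,7S)-bromocyclohexane TBDPS ether, via bromonium ion pair 22 (not isolated)
Conditions: (CF3)2CHOH (0.005 M), 2,6-di-tert-butyl-4-methylpyridine, 0→25 °C
Reagents that add atoms: none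
Why: Proposed new method: in (CF3)2CHOH the tertiary trifluoroacetate ionises with anchimeric help from the anti C6 bromine, so the enantiopure bromonium ion 22 forms at one defined site with no external Br+ (the other alkenes are never exposed to an electrophile); the tethered 2-(silylmethyl)alkene attacks C7 anti to bromine through a chair transition state with Br, the C8 chain and the C1 benzyl group equatorial (setting 7S and 2R, with 6S carried over), and loss of Me3Si+ from the β-silyl cation fixes the exocyclic C3 methylene; high dilution and the hindered base suppress alkene-to-alkene Br+ transfer and protodesilylation; the closest known reaction types are the enantiospecific solvolytic generation of bromonium ions from vicinal bromochlorides or bromohydrin derivatives in fluorinated alcohols (to my knowledge so far captured by arenes, solvent or simple alkenes) and Sakurai-type allylsilane-terminated cation–olefin cyclisation.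

Step 15
Reactants: 23 (2R,6S,7S)-bromocyclohexane TBDPS ether
Product: 24 (2R,6S,7S)-bromocyclohexane C9 alcohol
Conditions: HF·pyridine, pyridine, THF, 0 °C→rt
Reagents that add atoms: none
Why: Fluoride-mediated desilylation of the primary TBDPS ether; the MOM ether, methyl ester and hindered secondary bromide are inert.

Step 16
Reactants: 24 (2R,6S,7S)-bromocyclohexane C9 alcohol
Product: 25 (2R,6S,7S)-bromocyclohexane C9 iodide
Conditions: I2, PPh3, imidazole, CH2Cl2, 0 °C→rt
Reagents that add atoms: iodine, II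
Why: Appel-type (Garegg–Samuelsson) iodination converts the unhindered primary alcohol by SN2 and does not touch the neopentyl-like secondary bromide.

Step 17
Reactants: 26 pent-4-ynoic acid
Product: 28 N-methoxy-N-methylpent-4-ynamide, via acyl imidazole 27 (not isolated)
Conditions: 1,1′-carbonyldiimidazole, CH2Cl2, rt; then MeNH(OMe)·HCl, rt
Reagents that add atoms: N,O-dimethylhydroxylamine hydrochloride, CNOC.Cl
Why: Amide coupling through the acyl imidazole gives the Weinreb amide.

Step 18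
Reactants: 28 N-methoxy-N-methylpent-4-ynamide
Product: 29 2-methylhept-1-en-6-yn-3-one
Conditions: CH2=C(CH3)MgBr (2.2 equiv), THF, −20→0 °C; aq. NH4Cl
Reagents that add atoms: isopropenylmagnesium bromide, CC(=C)[Mg]Br
Why: Weinreb ketone synthesis, in which the chelated tetrahedral intermediate survives until work-up and so prevents over-addition and conjugate addition to the enone.

Step 19
Reactants: 29 2-methylhept-1-en-6-yn-3-one
Product: 30 (3S)-2-methylhept-1-en-6-yn-3-ol
Conditions: (R)-2-methyl-CBS-oxazaborolidine (20 mol %), catecholborane, toluene, −78 °C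
Reagents that add atoms: none
Why: Corey–Bakshi–Shibata reduction with the α-branched isopropenyl group as the large substituent delivers hydride to one carbonyl face and sets 14S, and catecholborane at −78 °C does not hydroborate the alkyne or alkene.

Step 20
Reactants: 30 (3S)-2-methylhept-1-en-6-yn-3-ol
Product: 31 (3S)-3-(TBS-oxy)-2-methylhept-1-en-6-yne
Conditions: TBSCl, imidazole, DMF, rt
Reagents that add atoms: tert-butyl(chloro)dimethylsilane, CC(C)(C)[Si](C)(C)Cl
Why: Silyl ether formation protects the allylic alcohol for the organoaluminium and organozinc steps.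

Step 21
Reactants: 31 (3S)-3-(TBS-oxy)-2-methylhept-1-en-6-yne
Product: 33 (3S,6E)-7-iodo-2,6-dimethyl-3-(TBS-oxy)hepta-1,6-diene, via vinylalane 32 (not isolated)
Conditions: AlMe3, Cp2ZrCl2 (20 mol %), CH2Cl2, 0 °C→rt; then I2, THF, −30 °C
Reagents that add atoms: trimethylaluminium, C[Al](C)C; iodine, II
Why: Negishi carboalumination (syn, Me on the internal carbon) followed by iododealumination with retention gives the E vinyl iodide, and the 1,1-disubstituted alkene is not carbometalated.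

Step 22
Reactants: 25 (2R,6S,7S)-bromocyclohexane C9 iodide; 33 (3S,6E)-7-iodo-2,6-dimethyl-3-(TBS-oxy)hepta-1,6-diene
Product: 35 (2R,6S,7S,10E,14S)-coupled TBS ether methyl ester, via alkylzinc iodide 34 (not isolated)
Conditions: 25, Zn, LiCl, THF, 40 °C; then 33, PdCl2(dppf) (5 mol %), THF/NMP, 40 °C
Reagents that add atoms: none
Why: Negishi cross-coupling, in which zinc inserts into the primary C–I bond (not into the hindered secondary C–Br) and palladium-catalysed sp3–sp2 coupling with the vinyl iodide proceeds with retention to form C9–C10 and the 10E alkene.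

Step 23
Reactants: 35 (2R,6S,7S,10E,14S)-coupled TBS ether methyl ester
Product: 36 (2R,6S,7S,10E,14S)-hydroxy methyl ester
Conditions: HF·pyridine, pyridine, THF, 0 °C→rt
Reagents that add atoms: none
Why: Fluoride-mediated desilylation frees the C14 allylic alcohol without affecting the MOM ether, ester or bromide.

Step 24
Reactants: 36 (2R,6S,7S,10E,14S)-hydroxy methyl ester
Product: 37 (2R,6S,7S,10E,14S)-seco acid
Conditions: LiOH, THF/MeOH/H2O, 40 °C; aq. HCl to pH 4 at 0 °C
Reagents that add atoms: lithium hydroxide, [Li+].[OH-]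
Why: Saponification of the methyl benzoate; the equatorial neopentyl-like bromide has no anti-periplanar hydrogen and resists substitution or elimination.

Step 25
Reactants: 37 (2R,6S,7S,10E,14S)-seco acid
Product: 39 (2R,6S,7S,10E,14S)-macrolactone MOM ether, via mixed anhydride 38 (not isolated)
Conditions: 2,4,6-trichlorobenzoyl chloride, Et3N, THF, rt; then slow addition to DMAP, toluene (0.001 M), 70 °C
Reagents that add atoms: none
Why: Yamaguchi macrolactonisation (DMAP acyl transfer from the mixed anhydride under high dilution) closes the 15-membered ring with retention at C14 because the C14–O bond is never broken.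

Step 26
Reactants: 39 (2R,6S,7S,10E,14S)-macrolactone MOM ether
Product: 40 (2R,6S,7S,10S,11S,14S)-epoxy macrolactone MOM ether
Conditions: ent-Shi ketone (L-sorbose-derived, 50 mol %), KHSO5 (as 2KHSO5·KHSO4·K2SO4), K2CO3, Bu4NHSO4, MeCN/CH2(OMe)2/H2O, pH 10.5, −5 °C
Reagents that add atoms: potassium peroxymonosulfate KHSO5, [K+].[O-]S(=O)(=O)OO
Why: Shi epoxidation with the enantiomeric ketone attacks the trisubstituted C10=C11 alkene ahead of the two 1,1-disubstituted alkenes and sets 10S,11S under catalyst control.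

Step 27
Reactants: 40 (2R,6S,7S,10S,11S,14S)-epoxy macrolactone MOM ether
Product: 41 O-MOM bromophycolide E
Conditions: Li2NiBr4, THF, 0 °C→rt
Reagents that add atoms: dilithium tetrabromonickelate Li2NiBr4, [Li+].[Li+].Br[Ni-2](Br)(Br)Br
Why: SN2 opening of the epoxide by bromide at the secondary C10 with inversion gives the 10R bromide anti to the retained 11S tertiary alcohol.

Step 28
Reactants: 41 O-MOM bromophycolide E
Product: 42 bromophycolide E
Conditions: ZnBr2, n-PrSH, CH2Cl2, 0 °C, 10 min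
Reagents that add atoms: none
Why: Lewis-acid/thiol acetal exchange cleaves the aryl MOM ether within minutes without base, so the bromohydrin cannot close to an epoxide and the allylic ester stays intact.

## Compound list

1 | but-3-yn-1-ol | C#CCCO | starting material
2 | (but-3-yn-1-yloxy)(tert-butyl)diphenylsilane | C#CCCO[Si](c1ccccc1)(c1ccccc1)C(C)(C)C | intermediate
3 | [(1E)-4-(TBDPS-oxy)-2-methylbut-1-en-1-yl]dimethylalane | C[Al](C)/C=C(\C)CCO[Si](c1ccccc1)(c1ccccc1)C(C)(C)C | intermediate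
4 | lithium butyl[(1E)-4-(TBDPS-oxy)-2-methylbut-1-en-1-yl]dimethylalanate | [Li+].CCCC[Al-](C)(C)/C=C(\C)CCO[Si](c1ccccc1)(c1ccccc1)C(C)(C)C | intermediate
5 | (2E)-5-(TBDPS-oxy)-3-methylpent-2-en-1-ol | OC/C=C(\C)CCO[Si](c1ccccc1)(c1ccccc1)C(C)(C)C | intermediate
6 | (2E)-1-bromo-5-(TBDPS-oxy)-3-methylpent-2-ene | BrC/C=C(\C)CCO[Si](c1ccccc1)(c1ccccc1)C(C)(C)C | intermediate
7 | methyl acetoacetate (methyl 3-oxobutanoate) | COC(=O)CC(C)=O | starting material
8 | lithium sodium 1,3-dienolate (dianion) of methyl acetoacetate | [Li+].[Na+].COC([O-])=CC([O-])=C | intermediate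
9 | methyl (6E)-9-(TBDPS-oxy)-7-methyl-3-oxonon-6-enoate | COC(=O)CC(=O)CC/C=C(\C)CCO[Si](c1ccccc1)(c1ccccc1)C(C)(C)C | intermediate
10 | methyl (2Z,6E)-9-(TBDPS-oxy)-7-methyl-3-{[(trifluoromethyl)sulfonyl]oxy}nona-2,6-dienoate | COC(=O)/C=C(\OS(=O)(=O)C(F)(F)F)CC/C=C(\C)CCO[Si](c1ccccc1)(c1ccccc1)C(C)(C)C | intermediate
11 | methyl (2Z,6E)-9-(TBDPS-oxy)-7-methyl-3-[(trimethylsilyl)methyl]nona-2,6-dienoate | COC(=O)/C=C(\C[Si](C)(C)C)CC/C=C(\C)CCO[Si](c1ccccc1)(c1ccccc1)C(C)(C)C | intermediate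
12 | methyl (2Z)-5-[(2R,3R)-3-(2-TBDPS-oxyethyl)-3-methyloxiran-2-yl]-3-[(trimethylsilyl)methyl]pent-2-enoate | COC(=O)/C=C(\C[Si](C)(C)C)CC[C@H]1O[C@]1(C)CCO[Si](c2ccccc2)(c2ccccc2)C(C)(C)C | intermediate
13 | (2Z)-5-[(2R,3R)-3-(2-TBDPS-oxyethyl)-3-methyloxiran-2-yl]-3-[(trimethylsilyl)methyl]pent-2-en-1-ol | OC/C=C(\C[Si](C)(C)C)CC[C@H]1O[C@]1(C)CCO[Si](c2ccccc2)(c2ccccc2)C(C)(C)C | intermediate
14 | methanesulfonate of 13 | CS(=O)(=O)OC/C=C(\C[Si](C)(C)C)CC[C@H]1O[C@]1(C)CCO[Si](c2ccccc2)(c2ccccc2)C(C)(C)C | intermediate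
15 | tert-butyl(2-{(2R,3R)-3-[(3Z)-5-chloro-3-[(trimethylsilyl)methyl]pent-3-en-1-yl]-2-methyloxiran-2-yl}ethoxy)diphenylsilane | ClC/C=C(\C[Si](C)(C)C)CC[C@H]1O[C@]1(C)CCO[Si](c2ccccc2)(c2ccccc2)C(C)(C)C | intermediate
16 | methyl 4-hydroxy-3-iodobenzoate | COC(=O)c1ccc(O)c(I)c1 | starting material
17 | methyl 3-iodo-4-(methoxymethoxy)benzoate | COCOc1ccc(cc1I)C(=O)OC | intermediate
18 | [5-(methoxycarbonyl)-2-(methoxymethoxy)phenyl]magnesium chloride (LiCl complex) | COCOc1ccc(cc1[Mg]Cl)C(=O)OC | intermediate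
19 | methyl 3-{(2Z)-5-[(2R,3R)-3-(2-TBDPS-oxyethyl)-3-methyloxiran-2-yl]-3-[(trimethylsilyl)methyl]pent-2-en-1-yl}-4-(methoxymethoxy)benzoate | COC(=O)c1ccc(OCOC)c(C/C=C(\C[Si](C)(C)C)CC[C@H]2O[C@]2(C)CCO[Si](c3ccccc3)(c3ccccc3)C(C)(C)C)c1 | intermediate
20 | methyl 3-[(2Z,6S,7R)-6-bromo-9-(TBDPS-oxy)-7-hydroxy-7-methyl-3-[(trimethylsilyl)methyl]non-2-en-1-yl]-4-(methoxymethoxy)benzoate | COC(=O)c1ccc(OCOC)c(C/C=C(\C[Si](C)(C)C)CC[C@H](Br)[C@](C)(O)CCO[Si](c2ccccc2)(c2ccccc2)C(C)(C)C)c1 | intermediate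
21 | methyl 3-[(2Z,6S,7R)-6-bromo-9-(TBDPS-oxy)-7-methyl-7-(trifluoroacetoxy)-3-[(trimethylsilyl)methyl]non-2-en-1-yl]-4-(methoxymethoxy)benzoate | COC(=O)c1ccc(OCOC)c(C/C=C(\C[Si](C)(C)C)CC[C@H](Br)[C@](C)(OC(=O)C(F)(F)F)CCO[Si](c2ccccc2)(c2ccccc2)C(C)(C)C)c1 | intermediate
22 | (6S,7S)-C6–C7 bridged bromonium (bromiranium) ion of the acyclic allylsilane, trifluoroacetate ion pair | COC(=O)c1ccc(OCOC)c(C/C=C(\C[Si](C)(C)C)CC[C@@H]2[Br+][C@@]2(C)CCO[Si](c3ccccc3)(c3ccccc3)C(C)(C)C)c1.[O-]C(=O)C(F)(F)F | intermediate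
23 | methyl 3-{[(1R,2S,3S)-3-bromo-2-(2-TBDPS-oxyethyl)-2-methyl-6-methylidenecyclohexyl]methyl}-4-(methoxymethoxy)benzoate | CC(C)(C)[Si](c1ccccc1)(c1ccccc1)OCC[C@@]2(C)[C@H](Cc3cc(ccc3OCOC)C(=O)OC)C(=C)CC[C@@H]2Br | intermediate
24 | methyl 3-{[(1R,2S,3S)-3-bromo-2-(2-hydroxyethyl)-2-methyl-6-methylidenecyclohexyl]methyl}-4-(methoxymethoxy)benzoate | OCC[C@@]1(C)[C@H](Cc2cc(ccc2OCOC)C(=O)OC)C(=C)CC[C@@H]1Br | intermediate
25 | methyl 3-{[(1R,2S,3S)-3-bromo-2-(2-iodoethyl)-2-methyl-6-methylidenecyclohexyl]methyl}-4-(methoxymethoxy)benzoate | ICC[C@@]1(C)[C@H](Cc2cc(ccc2OCOC)C(=O)OC)C(=C)CC[C@@H]1Br | intermediate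
26 | pent-4-ynoic acid | C#CCCC(=O)O | starting material
27 | 1-(1H-imidazol-1-yl)pent-4-yn-1-one | C#CCCC(=O)n1ccnc1 | intermediate
28 | N-methoxy-N-methylpent-4-ynamide | C#CCCC(=O)N(C)OC | intermediate
29 | 2-methylhept-1-en-6-yn-3-one | C=C(C)C(=O)CCC#C | intermediate
30 | (3S)-2-methylhept-1-en-6-yn-3-ol | C=C(C)[C@@H](O)CCC#C | intermediate
31 | tert-butyl(dimethyl){[(3S)-2-methylhept-1-en-6-yn-3-yl]oxy}silane | C=C(C)[C@@H](O[Si](C)(C)C(C)(C)C)CCC#C | intermediate
32 | [(1E,5S)-5-(TBS-oxy)-2,6-dimethylhepta-1,6-dien-1-yl]dimethylalane | C=C(C)[C@@H](O[Si](C)(C)C(C)(C)C)CC/C(C)=C/[Al](C)C | intermediate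
33 | tert-butyl{[(3S,6E)-7-iodo-2,6-dimethylhepta-1,6-dien-3-yl]oxy}dimethylsilane | C=C(C)[C@@H](O[Si](C)(C)C(C)(C)C)CC/C(C)=C/I | intermediate
34 | alkylzinc iodide from 25 (C9–ZnI; ring stereocentres as in 25) | I[Zn]CC[C@@]1(C)[C@H](Cc2cc(ccc2OCOC)C(=O)OC)C(=C)CC[C@@H]1Br | intermediate
35 | methyl 3-{[(1R,2S,3S)-3-bromo-2-[(3E,7S)-7-(TBS-oxy)-4,8-dimethylnona-3,8-dien-1-yl]-2-methyl-6-methylidenecyclohexyl]methyl}-4-(methoxymethoxy)benzoate | C=C(C)[C@@H](O[Si](C)(C)C(C)(C)C)CC/C(C)=C/CC[C@@]1(C)[C@H](Cc2cc(ccc2OCOC)C(=O)OC)C(=C)CC[C@@H]1Br | intermediate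
36 | methyl 3-{[(1R,2S,3S)-3-bromo-2-[(3E,7S)-7-hydroxy-4,8-dimethylnona-3,8-dien-1-yl]-2-methyl-6-methylidenecyclohexyl]methyl}-4-(methoxymethoxy)benzoate | C=C(C)[C@@H](O)CC/C(C)=C/CC[C@@]1(C)[C@H](Cc2cc(ccc2OCOC)C(=O)OC)C(=C)CC[C@@H]1Br | intermediate
37 | 3-{[(1R,2S,3S)-3-bromo-2-[(3E,7S)-7-hydroxy-4,8-dimethylnona-3,8-dien-1-yl]-2-methyl-6-methylidenecyclohexyl]methyl}-4-(methoxymethoxy)benzoic acid | C=C(C)[C@@H](O)CC/C(C)=C/CC[C@@]1(C)[C@H](Cc2cc(ccc2OCOC)C(=O)O)C(=C)CC[C@@H]1Br | intermediate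
38 | mixed anhydride of 37 with 2,4,6-trichlorobenzoic acid | C=C(C)[C@@H](O)CC/C(C)=C/CC[C@@]1(C)[C@H](Cc2cc(ccc2OCOC)C(=O)OC(=O)c3c(Cl)cc(Cl)cc3Cl)C(=C)CC[C@@H]1Br | intermediate
39 | (2R,6S,7S,10E,14S)-10,11-didehydro-10,11-dideoxy (alkene) macrolactone, O-MOM (15-membered lactone O–C14) | C=C(C)[C@@H]1CC/C(C)=C/CC[C@@]2(C)[C@H](Cc3cc(ccc3OCOC)C(=O)O1)C(=C)CC[C@@H]2Br | intermediate
40 | (2R,6S,7S,10S,11S,14S)-10,11-epoxy macrolactone, O-MOM | C=C(C)[C@@H]1CC[C@]4(C)O[C@H]4CC[C@@]2(C)[C@H](Cc3cc(ccc3OCOC)C(=O)O1)C(=C)CC[C@@H]2Br | intermediate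
41 | O-MOM bromophycolide E (2R,6S,7S,10R,11S,14S) | C=C(C)[C@@H]1CC[C@](C)(O)[C@H](Br)CC[C@@]2(C)[C@H](Cc3cc(ccc3OCOC)C(=O)O1)C(=C)CC[C@@H]2Br | intermediate
42 | bromophycolide E (2R,6S,7S,10R,11S,14S) | C=C(C)[C@@H]1CC[C@](C)(O)[C@H](Br)CC[C@@]2(C)[C@H](Cc3cc(ccc3O)C(=O)O1)C(=C)CC[C@@H]2Br | target

## Step count and risks

Total step count: 28. Longest linear sequence: 22 steps (steps 1–9, 11–16, 22–28).

Step 14 (the proposed new cyclisation). It can fail through slow ionisation, capture of the bromonium ion by solvent, protodesilylation, or Br+ transfer between alkenes with loss of enantiopurity. The fallback uses known chemistry, sets out from 11 and comes back at 23. Compound 11 is epoxidised with the enantiomeric (L-sorbose-derived) Shi ketone under the step 7 conditions to give the (6S,7S)-epoxy enoate F1. Reduction with i-Bu2AlH gives the (6S,7S)-epoxy allylic alcohol F2, which is converted through the mesylate F3 into the allylic chloride F4 and coupled with 18 as in step 11 to give the (6S,7S)-aryl epoxide F5. BF3·OEt2 in CH2Cl2 at −78 °C then triggers the known Lewis-acid, epoxide-initiated, allylsilane-terminated chair cyclisation. The epoxide opens at C7 with inversion and gives the equatorial C6 alcohol F6, which has the C2 and C7 configurations of 23 and the exocyclic methylene. Because the oxygen must be replaced by bromine with net retention, Dess–Martin oxidation gives the C6 ketone F7, LiBH(s-Bu)3 at −78 °C attacks from the equatorial side to give the axial C6 alcohol F8, and CBr4/PPh3 (Appel, inversion) gives 23. The Appel step on this hindered axial alcohol is the weak point of the fallback (elimination competes).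

Step 26 (Shi epoxidation inside the macrocycle). The conformation of the macrolactone may override the catalyst, or a 1,1-disubstituted alkene may compete. The fallback sets out from 39 and comes back at 41, bypassing 40. N-bromosuccinimide in THF/H2O (4:1) at 0 °C adds Br and OH anti and Markovnikov across C10=C11 under substrate control. The bromonium face required is the face opposite to the one the epoxide oxygen must occupy, so a macrocycle that resists the epoxidation is biased toward the correct bromohydrin. The two anti bromohydrins are separated by HPLC; no new compound is made (F0).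

Step 22 (Negishi coupling). Zinc insertion must distinguish the primary iodide from the secondary bromide, and the alkylpalladium intermediate must not undergo β-hydride loss. The fallback sets out from 25 and 33 and comes back at 35. The two iodides are joined directly by nickel-catalysed reductive cross-electrophile coupling (NiBr2(MeOCH2CH2OMe), 4,4′-di-tert-butyl-2,2′-bipyridine, Mn powder, N,N-dimethylacetamide, 25 °C). No organozinc reagent is preformed, and the primary iodide is activated well ahead of the hindered secondary bromide; no new compound is made (F0).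

Further compounds

F1 | step 14 | methyl (2Z)-5-[(2S,3S)-3-(2-TBDPS-oxyethyl)-3-methyloxiran-2-yl]-3-[(trimethylsilyl)methyl]pent-2-enoate | COC(=O)/C=C(\C[Si](C)(C)C)CC[C@@H]1O[C@@]1(C)CCO[Si](c2ccccc2)(c2ccccc2)C(C)(C)C
F2 | step 14 | (2Z)-5-[(2S,3S)-3-(2-TBDPS-oxyethyl)-3-methyloxiran-2-yl]-3-[(trimethylsilyl)methyl]pent-2-en-1-ol | OC/C=C(\C[Si](C)(C)C)CC[C@@H]1O[C@@]1(C)CCO[Si](c2ccccc2)(c2ccccc2)C(C)(C)C
F3 | step 14 | methanesulfonate of F2 | CS(=O)(=O)OC/C=C(\C[Si](C)(C)C)CC[C@@H]1O[C@@]1(C)CCO[Si](c2ccccc2)(c2ccccc2)C(C)(C)C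
F4 | step 14 | tert-butyl(2-{(2S,3S)-3-[(3Z)-5-chloro-3-[(trimethylsilyl)methyl]pent-3-en-1-yl]-2-methyloxiran-2-yl}ethoxy)diphenylsilane | ClC/C=C(\C[Si](C)(C)C)CC[C@@H]1O[C@@]1(C)CCO[Si](c2ccccc2)(c2ccccc2)C(C)(C)C
F5 | step 14 | methyl 3-{(2Z)-5-[(2S,3S)-3-(2-TBDPS-oxyethyl)-3-methyloxiran-2-yl]-3-[(trimethylsilyl)methyl]pent-2-en-1-yl}-4-(methoxymethoxy)benzoate | COC(=O)c1ccc(OCOC)c(C/C=C(\C[Si](C)(C)C)CC[C@@H]2O[C@@]2(C)CCO[Si](c3ccccc3)(c3ccccc3)C(C)(C)C)c1
F6 | step 14 | methyl 3-{[(1R,2S,3S)-3-hydroxy-2-(2-TBDPS-oxyethyl)-2-methyl-6-methylidenecyclohexyl]methyl}-4-(methoxymethoxy)benzoate | CC(C)(C)[Si](c1ccccc1)(c1ccccc1)OCC[C@@]2(C)[C@H](Cc3cc(ccc3OCOC)C(=O)OC)C(=C)CC[C@@H]2O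
F7 | step 14 | methyl 3-{[(1R,2S)-2-(2-TBDPS-oxyethyl)-2-methyl-6-methylidene-3-oxocyclohexyl]methyl}-4-(methoxymethoxy)benzoate | CC(C)(C)[Si](c1ccccc1)(c1ccccc1)OCC[C@@]2(C)[C@H](Cc3cc(ccc3OCOC)C(=O)OC)C(=C)CCC2=O
F8 | step 14 | methyl 3-{[(1R,2S,3R)-3-hydroxy-2-(2-TBDPS-oxyethyl)-2-methyl-6-methylidenecyclohexyl]methyl}-4-(methoxymethoxy)benzoate | CC(C)(C)[Si](c1ccccc1)(c1ccccc1)OCC[C@@]2(C)[C@H](Cc3cc(ccc3OCOC)C(=O)OC)C(=C)CC[C@H]2O
F0 | step 26 | none | none
F0 | step 22 | none | none
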